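**Strategy.** The cyclohexane ring is read as a Diels–Alder adduct. Its C(CH3)2–CHBr bond and its CH–C(CH3)(O) ring-fusion bond flank the C(CH3)2–CH bond, so the gem-dimethyl carbon and the fusion CH are the two dienophile carbons and the other four ring carbons a diene. One auxiliary-controlled [4+2] between (E)-penta-1,3-diene and a 3-methylbut-2-enoate makes both bonds, the carbocycle and the cis CH/C–CH3 pair at once. The adduct is oxidised at two ring C–H bonds, locked as a ketal that later delivers the ditertiary ether, brominated by hydrogen-atom transfer, and closed to the ten-membered ring by two B-alkyl Suzuki couplings before epoxidation.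

Key step: step 2

Numbering used in the text: ring C1 = CHBr, C2 = C(CH3)2, C3 = fusion CH, C4 = fusion C(CH3)O, C5 and C6 = CH2; C7 = the carbon on C3; C8 = the quaternary ether carbon.

Assumption 1: the TiCl4 chelate of the (R)-pantolactone ester is attacked on the face that gives adduct 5 as drawn; if the sense is the opposite, (S)-pantolactone is used in the same way.

Assumption 2: ketal 11 equilibrates under the acid catalyst to the epimer with the alkynyl group axial and the methyl group equatorial on the 1,3-dioxane.

Step 1
Reactants: 1 (R)-pantolactone; 2 3-methylbut-2-enoyl chloride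
Product: 3 (R)-pantolactonyl 3-methylbut-2-enoate
Conditions: Et3N, DMAP (cat.), CH2Cl2, 0 °C to rt
Reagents that add atoms: none
Why: DMAP-catalysed acylation of the secondary alcohol, which touches no stereocentre.

Step 2
Reactants: 3 (R)-pantolactonyl 3-methylbut-2-enoate; 4 (E)-penta-1,3-diene
Product: 5 pantolactonyl cis-2,6,6-trimethylcyclohex-3-ene-1-carboxylate
Conditions: TiCl4 (0.5 equiv), CH2Cl2, −40 to −10 °C
Reagents that add atoms: none
Why: TiCl4 chelates the ester and lactone carbonyls of 3 and turns the sluggish β,β-disubstituted acrylate into a polarised s-cis dienophile that adds the diene in a concerted, asynchronous [4+2] cycloaddition, the unsubstituted diene terminus bonding to the C(CH3)2 carbon (C1–C2) and the methyl-bearing terminus to the α-carbon (C3–C4). The closest known reactions are the AlCl3-catalysed Diels–Alder reaction of (E)-penta-1,3-diene with 4-methylpent-3-en-2-one (the δ-damascone ring synthesis) and the TiCl4-mediated cycloadditions of pantolactone acrylates. The cyclohexene is the only ring closed, in one step that is suprafacial on both partners. The cis relation of ester and methyl at C3 and C4 follows from the endo transition state with the (E)-methyl group outside, and the absolute configuration from attack on the face of the chelate left open by the auxiliary. The step needs the regiochemistry with the gem-dimethyl carbon next to the ring CH2; the terminal methyl donor of the diene secures it, helped because the hindered β-carbon meets the unsubstituted diene terminus.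

Step 3
Reactants: 5 pantolactonyl cis-2,6,6-trimethylcyclohex-3-ene-1-carboxylate
Product: 6 allylic alcohol (OH on C1)
Conditions: SeO2 (0.5 equiv), t-BuOOH, CH2Cl2, rt
Reagents that add atoms: selenium dioxide O=[Se]=O; tert-butyl hydroperoxide CC(C)(C)OO
Why: SeO2 allylic oxidation (ene reaction, then [2,3] shift) prefers the allylic CH2 at C1 over the allylic CH at C4; the new carbinol configuration is irrelevant because it is oxidised in step 5.

Step 4
Reactants: 6 allylic alcohol
Product: 7 saturated hydroxy ester
Conditions: H2 (1 atm), Pd/C, EtOAc, rt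
Reagents that add atoms: none
Why: Heterogeneous hydrogenation of the cis-disubstituted ring alkene, with no stereocentre created.

Step 5
Reactants: 7 saturated hydroxy ester
Product: 8 hydroxy keto ester (C1 ketone, C4 tertiary OH)
Conditions: methyl(trifluoromethyl)dioxirane (3 equiv), CH2Cl2, 0 °C
Reagents that add atoms: methyl(trifluoromethyl)dioxirane CC1(OO1)C(F)(F)F
Why: Dioxirane oxidation turns the secondary alcohol into the ketone and inserts oxygen into the only tertiary C–H bond not deactivated by a neighbouring carbonyl (C4–H), with retention, so the C4–O configuration is the one set for C4–H in step 2.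

Step 6
Reactants: 8 hydroxy keto ester
Product: 9 triol
Conditions: LiAlH4, THF, 0 °C to rt
Reagents that add atoms: none
Why: Hydride reduction of ester and ketone gives the 1,3-diol (C4–OH, C7–OH) and frees the auxiliary; the C1 carbinol is a mixture that is reoxidised in step 8.

Step 7
Reactants: 9 triol; 10 4-(trimethylsilyl)but-3-yn-2-one
Product: 11 ketal alcohol
Conditions: i-PrOSiMe3, Me3SiOTf (cat.), CH2Cl2, −40 to 0 °C
Reagents that add atoms: none
Why: Noyori-type ketalisation of the only 1,3-diol pair gives the trans-fused 1,3-dioxane, which locks the cyclohexane chair with the C4 methyl axial; C8 equilibrates to the epimer with the small alkynyl group axial.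

Step 8
Reactants: 11 ketal alcohol
Product: 12 ketal ketone
Conditions: Dess–Martin periodinane, NaHCO3, CH2Cl2, rt
Reagents that add atoms: none
Why: Mild hypervalent-iodine oxidation of the hindered secondary alcohol, which leaves the ketal and silylalkyne intact.

Step 9
Reactants: 12 ketal ketone
Product: 13 vinyl bromide (C1(Br)=C6)
Conditions: P(OPh)3, Br2, Et3N (excess), CH2Cl2, −60 °C to reflux
Reagents that add atoms: bromine BrBr
Why: Ketone to vinyl bromide with the triphenyl phosphite–bromine reagent; the ketone can enolise only toward C6, and excess amine protects the ketal.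

Step 10
Reactants: 13 vinyl bromide
Product: 14 bromo ketal (C1–Br equatorial)
Conditions: Mn(dpm)3 (cat.), PhSiH3, t-BuOOH, i-PrOH, rt
Reagents that add atoms: none
Why: Hydrogen-atom-transfer hydrogenation puts H on C6 and then quenches the α-bromo radical at C1 from the axial direction of the locked chair (the other face is blocked by the axial C2 methyl), which sets C1 with bromine equatorial and cis to the C3 substituent.

Step 11
Reactants: 14 bromo ketal
Product: 15 ether alcohol (C4–O–C8 ether, C7–OH)
Conditions: CH2=CHAlEt2 (from CH2=CHMgBr and Et2AlCl), toluene, −20 to 0 °C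
Reagents that add atoms: diethyl(vinyl)aluminium C=C[Al](CC)CC
Why: Organoaluminium cleavage of a cyclic ketal: aluminium binds the less hindered primary oxygen, the C8–O bond to it ionises, and the vinyl group passes from aluminium to the face that oxygen left (retention), which forms the ditertiary ether and fixes C8.

Step 12
Reactants: 16 propyne
Product: 17 (E)-2-bromo-1-iodoprop-1-ene
Conditions: IBr, CH2Cl2, −78 °C
Reagents that add atoms: iodine monobromide IBr
Why: Anti addition of IBr to the alkyne, with bromide opening the iodonium ion at the substituted carbon, gives the E dihalide.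

Step 13
Reactants: 15 ether alcohol; 17 (E)-2-bromo-1-iodoprop-1-ene
Product: 19 alkenyl bromide alcohol, via bis(9-borabicyclononyl) adduct 18 (not isolated)
Conditions: 9-BBN (2.2 equiv), THF, 50 °C; then 17, Pd(dppf)Cl2, AsPh3, K3PO4 (aq), DMF, rt
Reagents that add atoms: none
Why: Anti-Markovnikov hydroboration of the only alkene, then B-alkyl Suzuki–Miyaura coupling at the C–I bond (more reactive than C–Br) with retention of the alkene geometry.

Step 14
Reactants: 19 alkenyl bromide alcohol
Product: 21 C3-vinyl compound, via aldehyde 20 (not isolated)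
Conditions: (COCl)2, DMSO, Et3N, CH2Cl2, −78 °C; then Ph3P=CH2 (from Ph3PCH3Br and KN(SiMe3)2), THF, −78 °C to rt
Reagents that add atoms: methylenetriphenylphosphorane C=P(c1ccccc1)(c1ccccc1)c1ccccc1
Why: One-pot Swern oxidation and Wittig methylenation; the aldehyde is not isolated, and its α-centre C3 already has the favoured equatorial configuration.

Step 15
Reactants: 21 C3-vinyl compound
Product: 24 macrocyclic enyne, via B-alkylborane 22 (not isolated), via silylated macrocycle 23 (not isolated)
Conditions: 9-BBN, THF, 50 °C; then slow addition to Pd(dppf)Cl2, AsPh3, Cs2CO3, DMF/THF/H2O (1 mM), 50 °C; then K2CO3, MeOH, rt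
Reagents that add atoms: none
Why: Hydroboration of the terminal vinyl group and intramolecular B-alkyl Suzuki–Miyaura coupling with the alkenyl bromide close the ten-membered ring with the E geometry carried over from 17; methanolysis then removes the alkyne silyl group.

Step 16
Reactants: 24 macrocyclic enyne
Product: 25 macrocyclic diene
Conditions: H2 (1 atm), Pd/CaCO3 poisoned with Pb(OAc)2, quinoline, EtOAc, rt
Reagents that add atoms: none
Why: Lindlar semi-hydrogenation of the terminal alkyne to the vinyl group; the trisubstituted ring alkene and the alkyl bromide do not react.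

Step 17
Reactants: 25 macrocyclic diene
Product: 26 target epoxide
Conditions: L-fructose-derived Shi ketone (30 mol%), KHSO5 (as 2KHSO5·KHSO4·K2SO4), K2CO3, Bu4NHSO4, MeCN/dimethoxymethane/aqueous buffer, 0 °C
Reagents that add atoms: potassium peroxymonosulfate [K+].[O-]S(=O)(=O)OO
Why: Shi epoxidation through the spiro dioxirane transition state oxidises the electron-rich (E)-trisubstituted alkene and not the vinyl group; the L-series ketone is chosen to give the (S,S)-epoxide under reagent control.

**Compound list**

1 | (R)-pantolactone, (3R)-3-hydroxy-4,4-dimethyloxolan-2-one | O=C1OCC(C)(C)[C@H]1O | starting material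
2 | 3-methylbut-2-enoyl chloride | CC(C)=CC(=O)Cl | starting material
3 | (3R)-4,4-dimethyl-2-oxooxolan-3-yl 3-methylbut-2-enoate | O=C1OCC(C)(C)[C@H]1OC(=O)C=C(C)C | intermediate
4 | (E)-penta-1,3-diene | C=C/C=C/C | starting material
5 | (3R)-4,4-dimethyl-2-oxooxolan-3-yl (1R,2R)-2,6,6-trimethylcyclohex-3-ene-1-carboxylate (ester and 2-methyl cis) | O=C1OCC(C)(C)[C@H]1OC(=O)[C@H]2C(C)(C)CC=C[C@H]2C | intermediate
6 | 5-hydroxy derivative of 5 (allylic alcohol next to the gem-dimethyl carbon, both carbinol epimers) | O=C1OCC(C)(C)[C@H]1OC(=O)[C@H]2C(C)(C)C(O)C=C[C@H]2C | intermediate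
7 | pantolactonyl 3-hydroxy-2,2,6-trimethylcyclohexane-1-carboxylate (ester and 6-methyl cis, carbinol epimers) | O=C1OCC(C)(C)[C@H]1OC(=O)[C@H]2C(C)(C)C(O)CC[C@H]2C | intermediate
8 | pantolactonyl (1S,6S)-6-hydroxy-2,2,6-trimethyl-3-oxocyclohexane-1-carboxylate (tertiary OH trans to the ester) | O=C1OCC(C)(C)[C@H]1OC(=O)[C@H]2C(C)(C)C(=O)CC[C@]2(C)O | intermediate
9 | (1S,2R)-2-(hydroxymethyl)-1,3,3-trimethylcyclohexane-1,4-diol (CH2OH trans to the tertiary OH, C4 carbinol epimers) | OC[C@H]1C(C)(C)C(O)CC[C@]1(C)O | intermediate
10 | 4-(trimethylsilyl)but-3-yn-2-one | CC(=O)C#C[Si](C)(C)C | starting material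
11 | ketal alcohol: trans-fused 1,3-dioxane from the tertiary OH and CH2OH of 9 with 10, methyl equatorial and trimethylsilylethynyl axial on the ketal carbon, ring CH–OH free | C[Si](C)(C)C#C[C@@]1(C)OC[C@H]2C(C)(C)C(O)CC[C@]2(C)O1 | intermediate
12 | ketal ketone (ketone next to the gem-dimethyl carbon) | C[Si](C)(C)C#C[C@@]1(C)OC[C@H]2C(C)(C)C(=O)CC[C@]2(C)O1 | intermediate
13 | ketal vinyl bromide | C[Si](C)(C)C#C[C@@]1(C)OC[C@H]2C(C)(C)C(Br)=CC[C@]2(C)O1 | intermediate
14 | bromo ketal (Br equatorial, cis to the CH2O substituent) | C[Si](C)(C)C#C[C@@]1(C)OC[C@H]2C(C)(C)[C@@H](Br)CC[C@]2(C)O1 | intermediate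
15 | ether alcohol: bromocyclohexane with CH2OH on C3 and, on C4, the ether to the carbon bearing methyl, vinyl and trimethylsilylethynyl | OC[C@H]1C(C)(C)[C@@H](Br)CC[C@]1(C)O[C@](C)(C=C)C#C[Si](C)(C)C | intermediate
16 | propyne | CC#C | starting material
17 | (E)-2-bromo-1-iodoprop-1-ene | C/C(Br)=C\I | intermediate
18 | bis(9-BBN) adduct of 15 (B on the former vinyl terminus and on the primary oxygen) | O(B3C4CCCC3CCC4)C[C@H]1C(C)(C)[C@@H](Br)CC[C@]1(C)O[C@](C)(CCB5C6CCCC5CCC6)C#C[Si](C)(C)C | intermediate
19 | alkenyl bromide alcohol: 15 with the vinyl group replaced by (E)-4-bromopent-3-enyl | OC[C@H]1C(C)(C)[C@@H](Br)CC[C@]1(C)O[C@](C)(CC/C=C(\C)Br)C#C[Si](C)(C)C | intermediate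
20 | aldehyde of 19 (CHO on C3) | O=C[C@H]1C(C)(C)[C@@H](Br)CC[C@]1(C)O[C@](C)(CC/C=C(\C)Br)C#C[Si](C)(C)C | intermediate
21 | C3-vinyl compound (vinyl in place of CH2OH) | C=C[C@H]1C(C)(C)[C@@H](Br)CC[C@]1(C)O[C@](C)(CC/C=C(\C)Br)C#C[Si](C)(C)C | intermediate
22 | B-alkyl-9-BBN adduct of 21 (B on the terminal carbon of the former C3-vinyl group) | B1(C2CCCC1CCC2)CC[C@H]3C(C)(C)[C@@H](Br)CC[C@]3(C)O[C@](C)(CC/C=C(\C)Br)C#C[Si](C)(C)C | intermediate
23 | silylated macrocycle: ten-membered cyclic ether with (E)-trisubstituted alkene and trimethylsilylethynyl group | C[Si](C)(C)C#C[C@@]1(C)CC/C=C(\C)CC[C@H]2C(C)(C)[C@@H](Br)CC[C@]2(C)O1 | intermediate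
24 | macrocyclic enyne (ethynyl in place of the final vinyl) | C#C[C@@]1(C)CC/C=C(\C)CC[C@H]2C(C)(C)[C@@H](Br)CC[C@]2(C)O1 | intermediate
25 | macrocyclic diene (des-epoxy target) | C=C[C@@]1(C)CC/C=C(\C)CC[C@H]2C(C)(C)[C@@H](Br)CC[C@]2(C)O1 | intermediate
26 | CNP0243863.1 | C=C[C@@]1(C)CC[C@@H]2O[C@@]2(C)CC[C@H]2C(C)(C)[C@@H](Br)CC[C@]2(C)O1 | target

**Step count.** Total: 17 steps. Longest linear sequence: 16 steps (steps 1–11 and 13–17).

**Steps most likely to fail and their fallbacks**

Step 2. The β,β-disubstituted ester may react too slowly for the diene to survive TiCl4, and the auxiliary may discriminate the two faces poorly. The fallback sets out from 2 and 4: the acid chloride itself serves as the far more reactive dienophile (sealed tube, 60 °C, or ZnCl2 catalysis) and gives racemic cis-2,6,6-trimethylcyclohex-3-ene-1-carbonyl chloride F1. Acylation of 1 with F1 (Et3N, DMAP) gives 5 together with its diastereomer; the two are separated by crystallisation or chromatography, so the auxiliary acts as a resolving group. The route is rejoined at 5.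

Step 11. The ketal may ionise at the tertiary C–O bond instead of the primary one, which would leave the ether on the wrong oxygen. The fallback sets out from 14. Aqueous acetic acid hydrolyses the ketal to the bromo diol F2. TEMPO/PhI(OAc)2 followed by NaClO2 oxidises the primary alcohol to the β-hydroxy acid F3. Condensation of F3 with 10 (Me3SiCl, Et3N, then Me3SiOTf cat.) gives the 1,3-dioxan-4-one F4, in which only the acyloxy oxygen can leave. Opening with the same vinylalane gives the ether acid F5, and reduction of its mixed anhydride (ClCO2Et, Et3N, then NaBH4) returns to the route at 15.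

Step 15. β-Hydride elimination, protodeboronation and oligomerisation may outrun closure of the strained ten-membered ring. The fallback sets out from 21. Hydroboration with 9-BBN and oxidation with NaBO3 give the primary alcohol F6, and I2, PPh3 and imidazole convert it to the iodide F7. Activated Zn in dimethylacetamide inserts into the C–I bond only, and Pd(dppf)Cl2 under slow addition closes the ring by an intramolecular Negishi coupling with the alkenyl bromide to give 23. Desilylation (K2CO3, MeOH) returns to the route at 24.

**Further compounds**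

F1 | step 2 | racemic cis-2,6,6-trimethylcyclohex-3-ene-1-carbonyl chloride (one enantiomer drawn) | O=C(Cl)[C@H]1C(C)(C)CC=C[C@H]1C
F2 | step 11 | bromo diol: 4-bromo-2-(hydroxymethyl)-1,3,3-trimethylcyclohexan-1-ol, configuration as in 14 | OC[C@H]1C(C)(C)[C@@H](Br)CC[C@]1(C)O
F3 | step 11 | β-hydroxy acid: 3-bromo-6-hydroxy-2,2,6-trimethylcyclohexane-1-carboxylic acid, configuration as in 14 | OC(=O)[C@H]1C(C)(C)[C@@H](Br)CC[C@]1(C)O
F4 | step 11 | 1,3-dioxan-4-one from F3 and 10 (alkynyl axial) | C[Si](C)(C)C#C[C@@]1(C)OC(=O)[C@H]2C(C)(C)[C@@H](Br)CC[C@]2(C)O1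
F5 | step 11 | ether acid (15 with CO2H in place of CH2OH) | OC(=O)[C@H]1C(C)(C)[C@@H](Br)CC[C@]1(C)O[C@](C)(C=C)C#C[Si](C)(C)C
F6 | step 15 | primary alcohol from hydroboration–oxidation of 21 | OCC[C@H]1C(C)(C)[C@@H](Br)CC[C@]1(C)O[C@](C)(CC/C=C(\C)Br)C#C[Si](C)(C)C
F7 | step 15 | primary iodide from F6 | ICC[C@H]1C(C)(C)[C@@H](Br)CC[C@]1(C)O[C@](C)(CC/C=C(\C)Br)C#C[Si](C)(C)C
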